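**Assumption:** the target is drawn as the free tris(hydrogen sulfate). It would be handled as its pyridinium or sodium salt, and every structure below is written in the neutral acid form.

## Structural features

The target is a flavonol in which benzene ring A is fused across C4a–C8a to the 4-pyranone ring C, and ring C carries ring B, a 1,3,4-trisubstituted benzene, on C2 through the single bond C2–C1'. Oxygen sits on C3 (ring C), C7 (ring A) and C4' (ring B), each as a hydrogen sulfate ester, while C3' carries a methyl ether and C5, C6 and C8 are unsubstituted. The molecule is flat and has no stereocentre, so no stereocentres stand next to each other and the problem is one of regiochemistry and timing. The three sulfate monoesters are the fragile groups: they are strongly acidic, hydrolyse under acid catalysis, make the compound water-soluble, and tolerate neither silica chromatography nor organometallic or strongly reducing steps. The real difficulties are to place oxygen on C7 alone without carrying a ring A phenol through the carbanion chemistry, to have the C3 oxygen in place when ring C forms, and to sulfate three hydroxyls of different character completely, the C3 enol hydroxyl being hydrogen-bonded to the C4 carbonyl. The feature exploited is that O1 is bonded to C8a, ortho to the carbonyl-bearing C4a, while C7 is para to C4a. Both carbons are therefore activated by the C4 carbonyl for addition–elimination: a fluoride on C8a can be displaced by an internal enolate oxygen to close ring C, and a fluoride on C7 afterwards by an external alkoxide.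

## Logic of the disconnections

**12 ⇒ 11.** The three O–S bonds are cut first. The sulfates are the most labile and most polar groups and must come last. This turns an ionic, acid-sensitive product into a neutral triol that can be purified normally. The forward step must sulfate all three hydroxyls, including the chelated one on C3, and be worked up without exposure to acid and heat.

**11 ⇒ 10.** The three O–benzyl bonds are cut together. One protecting group for all three hydroxyls means one neutral, reductive deprotection that leaves the methyl ether and the pyranone alone. The forward step must cleave two aryl benzyl ethers and one enol benzyl ether without saturating C2=C3.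

**10 ⇒ 9.** The C7–O bond is cut to a C7–F bond. C7 is para to C4a, so a fluoride there is activated by the C4 carbonyl. Ring A then needs neither regioselective oxygenation nor a phenol protecting group during the organolithium and enolate steps. The forward step needs the alkoxide to substitute at C7 and not to add to C2 of the pyranone.

**9 ⇒ 8.** The O1–C8a bond is cut, which opens ring C and reduces the bicycle to an acyclic 2-alkoxy-1,3-diketone with an ortho fluoride as leaving group. This is the strategic simplification: the C3 oxygen, the C2 aryl group and the C4 carbonyl are all already in place in 8, and the product comes out at the aromatic oxidation level. The forward step must displace only the ortho fluoride, and 8 must survive base without retro-Claisen cleavage. The design of 8 was tuned in three ways. The C7 substituent stays fluorine, because a fluorine meta to the leaving fluoride raises the electrophilicity of C8a, whereas an alkoxy group there would lower the activation by the carbonyl. Both ether protecting groups are benzyl, so that they leave with the later C7 benzyl ether in one operation. The cyclisation solvent is chosen free of amine sources, so that the second fluoride is not attacked.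

**8 ⇒ 6 + 7.** The bond between the central carbon and the difluorobenzoyl carbonyl (C3–C4 of the chromone) is cut in a crossed-Claisen sense. This is convergent, and 7 is a bulk chemical that brings ring A with both fluorides. The forward step needs C-acylation in preference to O-acylation and must stop after one acylation.

**6 ⇒ 5 + 4.** The aryl–carbonyl bond of ring B is cut to 5, which is generated in the flask from 2, and to 4. This delivers the two-carbon unit with its oxygen already attached and benzylated. The forward step needs a single addition without over-addition, and halogen–metal exchange that outruns deprotonation of the benzyl ether.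

**2 ⇒ 1.** The O–benzyl bond is cut to a commercial bromophenol. The forward step is a routine etherification that must leave the aryl bromide alone.

**4 ⇒ 3.** The amide C–N bond is cut to a commercial acid chloride. The forward step is a routine N-acylation.

## Other disconnections considered

**Alternative 1:** The cut is C3–C4 of ring C. In the forward step an N-heterocyclic carbene would add to the ring A aldehyde of the tethered dialdehyde 4-(benzyloxy)-2-{1-[4-(benzyloxy)-3-methoxyphenyl]-2-oxoethoxy}benzaldehyde A2. The resulting acyl anion equivalent would add to the aliphatic aldehyde and close ring C as the 3-hydroxychroman-4-one A1, a mixture of stereoisomers.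
- In its favour: the closure is organocatalytic, mild and metal-free. The O1–C8a ether and the C7 oxygen would come ready-made from a salicylaldehyde-type building block. A1 carries a free C3 hydroxyl.
- Against it: A2 is an α-aryl-α-aryloxy acetaldehyde. It is prone to enolisation, hydrate formation and loss of phenoxide, and making it in the presence of a second aldehyde needs several steps. The carbene can also choose either aldehyde of A2; the less hindered aliphatic one is normally the better donor, which would reverse the sense of the union and put the carbonyl on C3 instead of C4. A1 is at the wrong oxidation level, so a dehydrogenation must follow that destroys both stereocentres the key step creates.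
- Comparison: on structure, A1 is the better of the two on one point, since the C7 oxygen is already present whereas 9 needs a further substitution. It also avoids organolithium chemistry. On mechanism, the chosen plan is more secure, because its selectivity is enforced by the tether and not decided by a catalyst. On step economy the two are at best equal, and the preparation of A2 and the extra oxidation would probably make this route longer.

**Alternative 2:** The cuts are C4a–C5 and C8–C8a, so ring A is built last. In the forward step the sulfinyl-bearing C5=C6 bond of 3-(benzyloxy)-2-[4-(benzyloxy)-3-methoxyphenyl]-5-(phenylsulfinyl)-4H-pyran-4-one A4 would undergo [4+2] cycloaddition with Danishefsky's diene, (E)-1-methoxy-3-(trimethylsilyloxy)buta-1,3-diene A5. Elimination of the sulfinyl and methoxy groups, with desilylation, would then give the 7-phenol A3.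
- In its favour: A5 is a strongly polarised diene, which fixes the C7 oxygen regiochemistry. Two C–C bonds form in one operation, and A3 already has a free C7 hydroxyl. A3 could go straight to hydrogenolysis, which saves the alkoxide substitution of the chosen plan; on that point it is the better route.
- Against it: A4 is a fully substituted 4-pyranone and would be harder to make than the flavone itself. Its C5=C6 bond is part of a vinylogous ester and is a reluctant dienophile. The heating that may be needed could trigger sulfoxide elimination from A4 before cycloaddition, and A5 is sensitive to moisture and acid. A benzene ring that can be bought in 7 would be rebuilt atom by atom.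
- Comparison: regiocontrol is equal, secured by the polarity of A5 there and by the tether here. On structure, both avoid a ring A phenol protecting group. On step economy the chosen plan is clearly shorter.

**Alternative 3:** The cuts are C4a–C4, C4–C3 and O1–C2. In the forward step zerovalent palladium would insert into the C–I bond of 5-(benzyloxy)-2-iodophenol A7. Carbonylation and coupling with the arylalkyne 1-(benzyloxy)-4-ethynyl-2-methoxybenzene A8 would give an ynone, which the phenol would close by 6-endo addition to the flavone A6.
- In its favour: it is the most convergent of all the options, with three bonds and ring C formed in one catalytic operation from the two simple partners A7 and A8 and the C7 oxygen already in place. In convergence it is better than the chosen plan.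
- Against it: A6 has no oxygen on C3. A separate C3 oxygenation (metalation–oxidation or epoxidation of C2=C3) on an electron-rich flavone would be needed, and this is the least predictable kind of step here. The 5-exo closure to an aurone can compete. A toxic gas under pressure is required, A7 needs a regioselective iodination, and A8 needs an alkynylation of its own.
- Comparison: on structure the chosen plan has the decisive advantage, because the C3 oxygen is built in from the two-carbon unit of 4. On mechanism, the SNAr closure has no endo/exo ambiguity. On step count the two are about equal.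

Key step: step 5

## Route

**Step 1**
Reactants: 1 4-bromo-2-methoxyphenol
Product: 2 1-(benzyloxy)-4-bromo-2-methoxybenzene
Conditions: BnBr, K2CO3, acetone, reflux
Reagents that add atoms: benzyl bromide, BrCc1ccccc1
Why: Williamson ether synthesis; the phenoxide of 1 displaces bromide from the benzylic halide by SN2, and the aryl bromide is inert under these conditions.

**Step 2**
Reactants: 3 benzyloxyacetyl chloride
Product: 4 2-(benzyloxy)-N-methoxy-N-methylacetamide
Conditions: MeNH(OMe)·HCl, Et3N, CH2Cl2, 0 °C → rt
Reagents that add atoms: N,O-dimethylhydroxylamine hydrochloride, CNOC.Cl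
Why: N-acylation of the hydroxylamine by the acid chloride (Weinreb amide formation); Et3N frees the amine and takes up the HCl.

**Step 3**
Reactants: 2 1-(benzyloxy)-4-bromo-2-methoxybenzene; 4 2-(benzyloxy)-N-methoxy-N-methylacetamide
Product: 6 2-(benzyloxy)-1-[4-(benzyloxy)-3-methoxyphenyl]ethan-1-one, via aryllithium 5 (not isolated)
Conditions: n-BuLi, THF, −78 °C; then 4, −78 → 0 °C; aq. NH4Cl
Reagents that add atoms: none
Why: Bromine–lithium exchange at −78 °C should outrun deprotonation of the benzyl ether; in the Weinreb ketone synthesis the N-methoxy chelate, reinforced by the α-benzyloxy oxygen, holds the tetrahedral adduct until the quench, so addition stops at the ketone.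

**Step 4**
Reactants: 6 2-(benzyloxy)-1-[4-(benzyloxy)-3-methoxyphenyl]ethan-1-one; 7 2,4-difluorobenzoyl chloride
Product: 8 2-(benzyloxy)-3-[4-(benzyloxy)-3-methoxyphenyl]-1-(2,4-difluorophenyl)propane-1,3-dione (racemic, configurationally labile)
Conditions: MgBr2·OEt2, i-Pr2NEt, CH2Cl2, 0 °C → rt; 1 M HCl work-up
Reagents that add atoms: none
Why: Soft enolisation gives a chelated magnesium enolate of the α-alkoxy ketone, which should undergo crossed-Claisen C-acylation with the acid chloride; the product is held as a magnesium diketonate, which guards against O-acylation and a second acylation until the acidic work-up.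

**Step 5**
Reactants: 8 2-(benzyloxy)-3-[4-(benzyloxy)-3-methoxyphenyl]-1-(2,4-difluorophenyl)propane-1,3-dione
Product: 9 3-(benzyloxy)-2-[4-(benzyloxy)-3-methoxyphenyl]-7-fluoro-4H-chromen-4-one
Conditions: K2CO3, dry DMSO, 60 °C
Reagents that add atoms: none
Why: K2CO3 removes the proton on the central carbon of 8, and the enolate oxygen on the ring B carbonyl adds to the fluorine-bearing ortho carbon of the difluorobenzoyl ring (the future C8a), giving a Meisenheimer anion whose charge runs through C4a into the C4 carbonyl and is further stabilised inductively by the second fluorine, which is meta to the site of attack. Loss of fluoride restores aromaticity and gives the pyranone 9 directly, with no dehydration step. The closest known reaction type is the base-mediated cyclisation of 1-(2-fluoroaryl)-1,3-diketones to chromones and flavones by intramolecular SNAr. Ring C closes as a six-membered ring by oxygen attack on a trigonal aromatic carbon: the closure is 6-exo with respect to the departing C–F bond, and its addition half is a 6-endo-trig conjugate addition across C8a=C4a–C4=O, reached by a small twist about C4–C4a that places the oxygen over the face of C8a. No stereocentre is formed, and the labile centre of 8 becomes the trigonal C3. The step needs ortho over para substitution and O- over C-attack; the tether secures both, because attack at the para carbon would require a bridged ring and attack through carbon or through the other enolate oxygen a four-membered ring. The para fluoride should survive because no external nucleophile is present, which is why DMSO is chosen over an amide solvent whose amine decomposition products could attack it.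

**Step 6**
Reactants: 9 3-(benzyloxy)-2-[4-(benzyloxy)-3-methoxyphenyl]-7-fluoro-4H-chromen-4-one
Product: 10 3,7-bis(benzyloxy)-2-[4-(benzyloxy)-3-methoxyphenyl]-4H-chromen-4-one
Conditions: BnOH (excess), KOt-Bu, THF/DMSO, 0 → 40 °C
Reagents that add atoms: benzyl alcohol, OCc1ccccc1
Why: Intermolecular SNAr; C7 is para to the carbonyl-bearing C4a, so the benzyloxide adduct is stabilised by the C4 carbonyl and fluoride is the best leaving group for this mechanism. Excess benzyl alcohol keeps tert-butoxide protonated, and the 2-aryl-3-benzyloxy substitution shields C2, where any alkoxide addition would in any case be reversible.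

**Step 7**
Reactants: 10 3,7-bis(benzyloxy)-2-[4-(benzyloxy)-3-methoxyphenyl]-4H-chromen-4-one
Product: 11 3,7-dihydroxy-2-(4-hydroxy-3-methoxyphenyl)-4H-chromen-4-one
Conditions: H2 (1 atm), Pd/C (10 wt% palladium on carbon), THF/MeOH, rt
Reagents that add atoms: none
Why: Catalytic hydrogenolysis of the two aryl benzyl ethers and the enol benzyl ether; the tetrasubstituted C2=C3 bond of the vinylogous ester and the methyl ether should be untouched at ambient pressure and temperature.

**Step 8**
Reactants: 11 3,7-dihydroxy-2-(4-hydroxy-3-methoxyphenyl)-4H-chromen-4-one
Product: 12 2-[3-methoxy-4-(sulfooxy)phenyl]-4-oxo-4H-chromene-3,7-diyl bis(hydrogen sulfate)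
Conditions: SO3·pyridine (excess), pyridine/DMF, 60 °C; MeOH quench; Sephadex LH-20; H+ exchange resin, 0 °C
Reagents that add atoms: sulfur trioxide–pyridine complex, O=S(=O)([O-])[n+]1ccccc1
Why: O-sulfation of phenolic and enolic hydroxyls by an SO3–amine complex; a large excess and gentle heating should carry the hydrogen-bonded C3 hydroxyl to completion, and the basic medium protects the sulfate esters from acid-catalysed hydrolysis during the reaction.

## Compound list

1 | 4-bromo-2-methoxyphenol | COc1cc(Br)ccc1O | starting material
2 | 1-(benzyloxy)-4-bromo-2-methoxybenzene | COc1cc(Br)ccc1OCc1ccccc1 | intermediate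
3 | benzyloxyacetyl chloride | O=C(Cl)COCc1ccccc1 | starting material
4 | 2-(benzyloxy)-N-methoxy-N-methylacetamide | CON(C)C(=O)COCc1ccccc1 | intermediate
5 | [4-(benzyloxy)-3-methoxyphenyl]lithium | [Li]c1ccc(OCc2ccccc2)c(OC)c1 | intermediate (not isolated)
6 | 2-(benzyloxy)-1-[4-(benzyloxy)-3-methoxyphenyl]ethan-1-one | COc1cc(C(=O)COCc2ccccc2)ccc1OCc1ccccc1 | intermediate
7 | 2,4-difluorobenzoyl chloride | O=C(Cl)c1ccc(F)cc1F | starting material
8 | 2-(benzyloxy)-3-[4-(benzyloxy)-3-methoxyphenyl]-1-(2,4-difluorophenyl)propane-1,3-dione (racemic, labile) | COc1cc(C(=O)C(OCc2ccccc2)C(=O)c2ccc(F)cc2F)ccc1OCc1ccccc1 | intermediate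
9 | 3-(benzyloxy)-2-[4-(benzyloxy)-3-methoxyphenyl]-7-fluoro-4H-chromen-4-one | COc1cc(-c2oc3cc(F)ccc3c(=O)c2OCc2ccccc2)ccc1OCc1ccccc1 | intermediate
10 | 3,7-bis(benzyloxy)-2-[4-(benzyloxy)-3-methoxyphenyl]-4H-chromen-4-one | COc1cc(-c2oc3cc(OCc4ccccc4)ccc3c(=O)c2OCc2ccccc2)ccc1OCc1ccccc1 | intermediate
11 | 3,7-dihydroxy-2-(4-hydroxy-3-methoxyphenyl)-4H-chromen-4-one | COc1cc(-c2oc3cc(O)ccc3c(=O)c2O)ccc1O | intermediate
12 | 2-[3-methoxy-4-(sulfooxy)phenyl]-4-oxo-4H-chromene-3,7-diyl bis(hydrogen sulfate) | COc1cc(-c2oc3cc(OS(=O)(=O)O)ccc3c(=O)c2OS(=O)(=O)O)ccc1OS(=O)(=O)O | target

## Step count and risks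

Total step count: 8. Longest linear sequence: 7 (steps 1, 3, 4, 5, 6, 7, 8); step 2 is a one-step branch. Compounds 2 and 4 are simple enough to be catalogue items, and buying them would remove steps 1 and 2.

**Step 5 (key step).**
- What may go wrong: retro-Claisen fragmentation of the diketone by adventitious hydroxide may compete with cyclisation. The hindered 2-substituted enolate may close slowly, and a stray nucleophile may attack the para fluoride too early.
- Fallback, from 2 to 11, leaving the SNAr logic altogether: aryllithium 5 would be quenched with DMF to give 4-(benzyloxy)-3-methoxybenzaldehyde F1. Claisen–Schmidt condensation of F1 with commercial 1-[4-(benzyloxy)-2-hydroxyphenyl]ethan-1-one (KOH, EtOH) should give the chalcone (E)-1-[4-(benzyloxy)-2-hydroxyphenyl]-3-[4-(benzyloxy)-3-methoxyphenyl]prop-2-en-1-one F2. Algar–Flynn–Oyamada oxidation (H2O2, NaOH, MeOH) should give 7-(benzyloxy)-2-[4-(benzyloxy)-3-methoxyphenyl]-3-hydroxy-4H-chromen-4-one F3. Hydrogenolysis of F3 (H2, Pd/C) rejoins the route at 11.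

**Step 4.**
- What may go wrong: O-acylation of the enolate or a second acylation of the product diketonate, and Lewis-acid-assisted loss of a benzyl ether on long exposure to the magnesium salt.
- Fallback, from 6 to 8, replacing acylation by aldol addition and oxidation: the lithium enolate of 6 (LiN(i-Pr)2, THF, −78 °C) would be added to commercial 2,4-difluorobenzaldehyde to give 2-(benzyloxy)-1-[4-(benzyloxy)-3-methoxyphenyl]-3-(2,4-difluorophenyl)-3-hydroxypropan-1-one F4 as a diastereomer mixture. Oxidation of F4 with Dess–Martin periodinane gives 8.

**Step 6.**
- What may go wrong: conjugate addition of the alkoxide at C2 with opening of the pyranone ring, or sluggish substitution because the vinylogous-ester carbonyl activates C7 only moderately.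
- Fallback, from 6 to 10, putting the C7 oxygen in before ring closure: commercial 4-(benzyloxy)-2-fluorobenzoic acid would be converted with oxalyl chloride into 4-(benzyloxy)-2-fluorobenzoyl chloride F5. Acylation of 6 with F5 under the conditions of step 4 should give 2-(benzyloxy)-1-[4-(benzyloxy)-2-fluorophenyl]-3-[4-(benzyloxy)-3-methoxyphenyl]propane-1,3-dione F6. The same O1–C8a closure (K2CO3, DMSO, at higher temperature because the para alkoxy group weakens the activation) would then give 10 directly.

**Step 8.**
- What may go wrong: incomplete sulfation at the hydrogen-bonded C3 hydroxyl, giving mixtures of partial sulfates, and hydrolysis of sulfate esters during isolation of the free acid.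
- Fallback, from 11 to 12, through neutral sulfate diesters: 11 would be treated with 2,2,2-trichloroethyl chlorosulfate (Et3N, DMAP, THF) to give 2-(3-methoxy-4-{[(2,2,2-trichloroethoxy)sulfonyl]oxy}phenyl)-4-oxo-4H-chromene-3,7-diyl bis(2,2,2-trichloroethyl) bis(sulfate) F7. F7 can be purified on silica and checked for complete substitution. Reductive removal of the trichloroethyl groups (zinc dust, HCO2NH4, MeOH) then gives 12.

## Further compounds

F1 | step 5 | 4-(benzyloxy)-3-methoxybenzaldehyde | COc1cc(C=O)ccc1OCc1ccccc1
F2 | step 5 | (E)-1-[4-(benzyloxy)-2-hydroxyphenyl]-3-[4-(benzyloxy)-3-methoxyphenyl]prop-2-en-1-one | COc1cc(/C=C/C(=O)c2ccc(OCc3ccccc3)cc2O)ccc1OCc1ccccc1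
F3 | step 5 | 7-(benzyloxy)-2-[4-(benzyloxy)-3-methoxyphenyl]-3-hydroxy-4H-chromen-4-one | COc1cc(-c2oc3cc(OCc4ccccc4)ccc3c(=O)c2O)ccc1OCc1ccccc1
F4 | step 4 | 2-(benzyloxy)-1-[4-(benzyloxy)-3-methoxyphenyl]-3-(2,4-difluorophenyl)-3-hydroxypropan-1-one (mixture of diastereomers) | COc1cc(C(=O)C(OCc2ccccc2)C(O)c2ccc(F)cc2F)ccc1OCc1ccccc1
F5 | step 6 | 4-(benzyloxy)-2-fluorobenzoyl chloride | O=C(Cl)c1ccc(OCc2ccccc2)cc1F
F6 | step 6 | 2-(benzyloxy)-1-[4-(benzyloxy)-2-fluorophenyl]-3-[4-(benzyloxy)-3-methoxyphenyl]propane-1,3-dione (racemic, labile) | COc1cc(C(=O)C(OCc2ccccc2)C(=O)c2ccc(OCc3ccccc3)cc2F)ccc1OCc1ccccc1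
F7 | step 8 | 2-(3-methoxy-4-{[(2,2,2-trichloroethoxy)sulfonyl]oxy}phenyl)-4-oxo-4H-chromene-3,7-diyl bis(2,2,2-trichloroethyl) bis(sulfate) | COc1cc(-c2oc3cc(OS(=O)(=O)OCC(Cl)(Cl)Cl)ccc3c(=O)c2OS(=O)(=O)OCC(Cl)(Cl)Cl)ccc1OS(=O)(=O)OCC(Cl)(Cl)Cl
A1 | alternative 1 | 7-(benzyloxy)-2-[4-(benzyloxy)-3-methoxyphenyl]-3-hydroxychroman-4-one (mixture of stereoisomers) | O=C1c2ccc(OCc3ccccc3)cc2OC(c2ccc(OCc3ccccc3)c(OC)c2)C1O
A2 | alternative 1 | 4-(benzyloxy)-2-{1-[4-(benzyloxy)-3-methoxyphenyl]-2-oxoethoxy}benzaldehyde (racemic) | O=Cc1ccc(OCc2ccccc2)cc1OC(C=O)c1ccc(OCc2ccccc2)c(OC)c1
A3 | alternative 2 | 3-(benzyloxy)-2-[4-(benzyloxy)-3-methoxyphenyl]-7-hydroxy-4H-chromen-4-one | COc1cc(-c2oc3cc(O)ccc3c(=O)c2OCc2ccccc2)ccc1OCc1ccccc1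
A4 | alternative 2 | 3-(benzyloxy)-2-[4-(benzyloxy)-3-methoxyphenyl]-5-(phenylsulfinyl)-4H-pyran-4-one (racemic at sulfur) | COc1cc(-c2occ(S(=O)c3ccccc3)c(=O)c2OCc2ccccc2)ccc1OCc1ccccc1
A5 | alternative 2 | (E)-1-methoxy-3-(trimethylsilyloxy)buta-1,3-diene | CO/C=C/C(=C)O[Si](C)(C)C
A6 | alternative 3 | 7-(benzyloxy)-2-[4-(benzyloxy)-3-methoxyphenyl]-4H-chromen-4-one | COc1cc(-c2cc(=O)c3ccc(OCc4ccccc4)cc3o2)ccc1OCc1ccccc1
A7 | alternative 3 | 5-(benzyloxy)-2-iodophenol | Oc1cc(OCc2ccccc2)ccc1I
A8 | alternative 3 | 1-(benzyloxy)-4-ethynyl-2-methoxybenzene | C#Cc1ccc(OCc2ccccc2)c(OC)c1
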